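Slowness is your first impression of the blue run: from 0.333 d to 3.00 d its target stands at 7% of the charge. The violet run, with a smaller charge, reads higher.

common to all: gas 1.8 mM (held)

|  | solid substrate | remark | time |
|---|---|---|---|
| violet | 0.026 M | run made earlier |  |
| blue | 0.10 M | run made earlier |  |
| flask | 0.052 M |  | 6.0 d |

| run | time / d | target / % |
|---|---|---|
| violet | 0.125 | 19 |
| violet | 0.333 | 26 |
| violet | 0.625 | 22 |
| violet | 1.67 | 21 |
| violet | 3.00 | 20 |
| violet | 8.00 | 19 |
| blue | 0.125 | 5 |
| blue | 0.333 | 7 |
| blue | 0.625 | 7 |
| blue | 1.67 | 7 |
| blue | 3.00 | 7 |
| blue | 8.00 | 9 |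

(readings scatter by 1.5 percentage points)

- solid substrate is a solid; its amount is given per volume of the solution
- at the start none of the solid substrate is in solution
- at the start none of the gas is in solution

1. the moment within 6.0 d at which there is most target
2. the amount of target, in percent of the solid substrate charged, at that time

Those fractions refer to different charges, so carry blue's plateau over to this flask by the ratio of the charges. The result, 13.5%, is the plateau share: the fraction of this flask's charge that the amount of target read on blue's plateau would make up, with the scatter of that reading. It is my estimate of the flask's peak yield.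

Now test it. Violet's highest reading, 26%, folded the same way, gives 13.0%, so the readings of the two runs point to about one height. But one number is not enough: violet's last reading is 0.731 of that highest reading, and the plateau share holds no clock, so I give no time from it.

The forecast says 14% at 0.8 d: “I expect a broad maximum there, followed by slow decline.”

The simulation gives 15.0% at 0.543 d.

    solid substrate ⇌ dissolved substrate, rate k1*(cs1 - [dissolved substrate]) while solid is left; crystals form when [dissolved substrate] > cs1 (solubility = 22.0 mM, k = 1.70 × 10⁻⁴ s⁻¹)
    dissolved substrate + partner → target (k = 0.0670 M⁻¹ s⁻¹)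
    dissolved substrate + target → side product (k = 0.00630 M⁻¹ s⁻¹)
    partner → decomposed reagent (k = 4.20 × 10⁻⁵ s⁻¹)
    gas ⇌ partner, rate k5*(csat - [partner]) (kL = 9.30 × 10⁻⁴ s⁻¹)
    target ⇌ isomer of the product (K = 1.20, k = 3.90 × 10⁻⁵ s⁻¹)

The forecast's time is 1.47 times the flask's. Target in this flask stands at 12.8% at 6.00 d. Now take the neighbouring flask, charged with 0.031 M of solid substrate. Folding blue's plateau reading by that charge gives a plateau share of 22.6%, and the neighbouring flask peaks at 22.0%. Target in the neighbouring flask stands at 17.6% at 6.00 d.

The runs are calculated from invented constants; scatter was added.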